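The eleven-membered carbocycle is disconnected at the C4–C5 single bond, the CH2–CH2 link of the 1,5-diene between the C3 exocyclic methylene and the C6=C7 alkene (ring atoms: C1=C2 trans alkene, C10 carbinol, C11 gem-dimethyl). Nickel(0) joins the two primary allylic bromide termini of an acyclic chain in one operation, closing the ring with all three alkenes and the C10 stereocentre already in place; it exploits the fact that C4 and C5 are both allylic and that the allyl unit centred on C3 has two identical CH2 termini. The precursor is the open-chain (R)-C10 silyl ether bis(allylic bromide), built from geranyl acetate by an enantioselective isobutyrate aldol and a Suzuki diene synthesis.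

Key step: step 12

Remark on locants: C1–C11 in the text refer to the target ring (C1=C2 E, C3 bearing =CH2, C4, C5, C6=C7(CH3) E, C8, C9, C10 bearing oxygen, C11 gem-dimethyl) and are kept for the acyclic intermediates; systematic names carry their own locants.
Assumption: the N-tosyl-L-valine/borane promoter is taken to direct the ketene acetal to the Si face of the aldehyde (R at C10), as in its established use with unbranched aliphatic aldehydes; N-tosyl-D-valine would give the antipode.

Step 1
Reactants: 1 geranyl acetate
Product: 2 6,7-epoxygeranyl acetate [(2E)-5-(3,3-dimethyloxiran-2-yl)-3-methylpent-2-en-1-yl acetate, racemic at the oxirane carbon]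
Conditions: mCPBA (1.05 equiv), NaHCO3, CH2Cl2, 0 °C
Reagents that add atoms: mCPBA, O=C(OO)c1cccc(Cl)c1
Why: Prilezhaev epoxidation, in which the peracid selects the electron-richer terminal isopropylidene alkene because the other trisubstituted alkene is deactivated by the allylic acetoxy group.

Step 2
Reactants: 2 6,7-epoxygeranyl acetate
Product: 3 (2E)-3-methyl-6-oxohex-2-en-1-yl acetate
Conditions: H5IO6 (1.1 equiv), THF/H2O, 0 °C
Reagents that add atoms: none
Why: Periodic acid opens the epoxide to the glycol (water adds at the tertiary carbon, so the aldehyde oxygen is the former oxirane oxygen) and cleaves it in a Malaprade-type reaction to the aldehyde and acetone, conditions under which the allylic acetate and the remaining alkene are stable.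

Step 3
Reactants: 3 (2E)-3-methyl-6-oxohex-2-en-1-yl acetate; 4 methyl trimethylsilyl dimethylketene acetal [1-methoxy-2-methyl-1-(trimethylsilyloxy)prop-1-ene]
Product: 5 methyl (3R,6E)-8-acetoxy-3-hydroxy-2,2,6-trimethyloct-6-enoate
Conditions: N-Ts-L-valine (1.1 equiv), BH3·THF (1.0 equiv), CH2Cl2, 0 to 25 °C; then 3 and 4 (1.2 equiv), −78 °C; pH 7 buffer
Reagents that add atoms: none
Why: Kiyooka-type Mukaiyama aldol, in which the valine-derived oxazaborolidinone (formed in the flask, stoichiometric) activates the aldehyde and shields its Re face so that the ketene acetal adds to the Si face and sets C10 as R under reagent control, the acetate and the alkene being inert at −78 °C.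

Step 4
Reactants: 5 methyl (3R,6E)-8-acetoxy-3-hydroxy-2,2,6-trimethyloct-6-enoate
Product: 6 methyl (3R,6E)-3,8-dihydroxy-2,2,6-trimethyloct-6-enoate
Conditions: K2CO3 (0.3 equiv), MeOH, 0 °C
Reagents that add atoms: none
Why: Base-catalysed transesterification (Zemplén type) removes the unhindered primary acetate, which would not survive the later hydride and palladium steps, while the α-quaternary methyl ester can only exchange degenerately with methanol and mild carbonate is not expected to induce retro-aldol cleavage.

Step 5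
Reactants: 6 methyl (3R,6E)-3,8-dihydroxy-2,2,6-trimethyloct-6-enoate
Product: 7 methyl (3R,6E)-3,8-bis[(tert-butyldimethylsilyl)oxy]-2,2,6-trimethyloct-6-enoate
Conditions: TBSOTf (2.5 equiv), 2,6-lutidine (4 equiv), CH2Cl2, −78 to 0 °C
Reagents that add atoms: TBSOTf, CC(C)(C)[Si](C)(C)OS(=O)(=O)C(F)(F)F
Why: Silylation with the silyl triflate, which is reactive enough for the secondary hydroxyl next to the quaternary carbon and protects the primary allylic hydroxyl in the same operation.

Step 6
Reactants: 7 methyl (3R,6E)-3,8-bis[(tert-butyldimethylsilyl)oxy]-2,2,6-trimethyloct-6-enoate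
Product: 8 (3R,6E)-3,8-bis[(tert-butyldimethylsilyl)oxy]-2,2,6-trimethyloct-6-en-1-ol
Conditions: DIBAL-H (2.5 equiv), CH2Cl2, −78 to 0 °C; aq. Rochelle salt
Reagents that add atoms: none
Why: Hydride reduction of the ester to the primary alcohol, taken to completion because partial reduction of hindered esters tends to give aldehyde/alcohol mixtures, with silyl ethers inert to the reagent.

Step 7
Reactants: 8 (3R,6E)-3,8-bis[(tert-butyldimethylsilyl)oxy]-2,2,6-trimethyloct-6-en-1-ol
Product: 9 (3R,6E)-3,8-bis[(tert-butyldimethylsilyl)oxy]-2,2,6-trimethyloct-6-enal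
Conditions: Dess–Martin periodinane (1.3 equiv), NaHCO3, CH2Cl2, 0 to 25 °C
Reagents that add atoms: none
Why: Dess–Martin oxidation of the neopentyl primary alcohol under buffered conditions gives an aldehyde without α-hydrogen, so neither epimerisation nor β-elimination of the silyloxy group can occur.

Step 8
Reactants: 9 (3R,6E)-3,8-bis[(tert-butyldimethylsilyl)oxy]-2,2,6-trimethyloct-6-enal; 10 2-(dichloromethyl)-4,4,5,5-tetramethyl-1,3,2-dioxaborolane
Product: 11 2-[(1E,4R,7E)-4,9-bis[(tert-butyldimethylsilyl)oxy]-3,3,7-trimethylnona-1,7-dien-1-yl]-4,4,5,5-tetramethyl-1,3,2-dioxaborolane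
Conditions: CrCl2 (8 equiv), LiI (4 equiv), THF, 25 °C
Reagents that add atoms: none
Why: Takai–Utimoto borylolefination, in which chromium(II) turns the gem-dichloride into a geminal dichromium species that adds to the aldehyde and eliminates to the E-alkenylboronate (C1=C2), the quaternary substituent reinforcing E selectivity and the silyl ethers being untouched.

Step 9
Reactants: 11 the E-alkenylboronate; 12 2-bromoprop-2-en-1-ol
Product: 13 (3E,6R,9E)-6,11-bis[(tert-butyldimethylsilyl)oxy]-5,5,9-trimethyl-2-methylideneundeca-3,9-dien-1-ol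
Conditions: PdCl2(dppf)·CH2Cl2 (5 mol %), K3PO4 (3 equiv), THF/H2O (5:1), 50 °C
Reagents that add atoms: none
Why: Suzuki–Miyaura alkenyl–alkenyl coupling with retention of the boronate geometry forms the C2–C3 bond and the cross-conjugated diene in one step, the free hydroxyl and both silyl ethers tolerating aqueous phosphate.

Step 10
Reactants: 13 (3E,6R,9E)-6,11-bis[(tert-butyldimethylsilyl)oxy]-5,5,9-trimethyl-2-methylideneundeca-3,9-dien-1-ol
Product: 14 (2E,6R,8E)-6-[(tert-butyldimethylsilyl)oxy]-3,7,7-trimethyl-10-methylideneundeca-2,8-diene-1,11-diol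
Conditions: HF·pyridine, pyridine, THF, 0 °C
Reagents that add atoms: none
Why: Fluoride desilylation under kinetic control cleaves the unhindered primary allylic silyl ether at C5 far faster than the secondary one at C10, which is shielded by quaternary C11, and pyridine buffering protects the dienyl carbinol from ionisation.

Step 11
Reactants: 14 (2E,6R,8E)-6-[(tert-butyldimethylsilyl)oxy]-3,7,7-trimethyl-10-methylideneundeca-2,8-diene-1,11-diol
Product: 15 tert-butyl{[(2E,6R,8E)-1,11-dibromo-3,7,7-trimethyl-10-methylideneundeca-2,8-dien-6-yl]oxy}dimethylsilane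
Conditions: CBr4 (2.6 equiv), PPh3 (2.6 equiv), CH2Cl2, −20 to 0 °C; used at once
Reagents that add atoms: carbon tetrabromide, BrC(Br)(Br)Br
Why: Appel reaction, in which both primary allylic alcohols are displaced by bromide through alkoxyphosphonium ions under neutral conditions that spare the C10 silyl ether, the diene and the E alkene, an SN2′ path at the C3 unit giving the same compound.

Step 12
Reactants: 15 the (R)-bis(allylic bromide) C10 silyl ether
Product: 16 tert-butyldimethyl{[(1R,3E,8E)-2,2,9-trimethyl-5-methylidenecycloundeca-3,8-dien-1-yl]oxy}silane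
Conditions: Ni(CO)4 (6 equiv), NMP, 50 °C, Ar, closed system; 15 added over 12 h (final ≤0.005 M)
Reagents that add atoms: none
Why: Ni(0) adds oxidatively to both allylic C–Br bonds with loss of CO so that nickel carries both chain ends as η3-allyl ligands, and CO-induced C–C reductive elimination from the bis(allyl)nickel(II) species joins C4 to C5 and expels NiBr2. The closest known reaction type is the nickel carbonyl cyclisation of α,ω-bis(allylic bromides) to macrocyclic 1,5-dienes, eleven-membered humulene-type rings included. The eleven-membered ring closes head-to-head between the two primary termini from a nickel-bridged intermediate, so the chain ends meet in the coordination sphere and not by free end-to-end encounter, and slow addition at high dilution suppresses chain-to-chain coupling. No stereocentre is formed, and C10, remote from both allyl units, is untouched. The step needs bond formation at C5 and not C7 with the 6E geometry kept: the 2-vinylallyl unit centred on C3 has two equivalent CH2 termini so either gives the same constitution, coupling at fully substituted C7 is sterically disfavoured and would give a more strained nine-membered ring, and E/Z exchange of the C5–C7 allyl requires an η1 form bound at tertiary C7, its slowest isomerisation path. Ni(CO)4 is preferred to ligand-free Ni(0) because CO-saturated nickel does not draw the 1,3-diene into oligomerisation.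

Step 13
Reactants: 16 the macrocyclic (R)-silyl ether
Product: 17 (1R,3E,8E)-2,2,9-trimethyl-5-methylidenecycloundeca-3,8-dien-1-ol
Conditions: TBAF (5 equiv), THF, 50 °C
Reagents that add atoms: none
Why: Fluoride cleavage of the Si–O bond, run with excess reagent and warming because the site is hindered by C11, which the base-stable hydrocarbon triene tolerates, whereas acid (risk of transannular cyclisation) is avoided.

Step 14
Reactants: 18 vanillic acid
Product: 20 4-[(tert-butyldimethylsilyl)oxy]-3-methoxybenzoic acid, via silyl ester silyl ether 19 (not isolated)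
Conditions: TBSCl (2.5 equiv), imidazole (5 equiv), DMF, 25 °C; then AcOH/THF/H2O (3:1:1), 25 °C
Reagents that add atoms: TBSCl, CC(C)(C)[Si](C)(C)Cl
Why: Exhaustive silylation followed by selective hydrolysis of the far more labile silyl ester leaves the aryl silyl ether and gives the phenol-protected acid.

Step 15
Reactants: 20 4-[(tert-butyldimethylsilyl)oxy]-3-methoxybenzoic acid
Product: 21 4-[(tert-butyldimethylsilyl)oxy]-3-methoxybenzoyl chloride
Conditions: (COCl)2 (1.5 equiv), DMF (cat.), CH2Cl2, 0 to 25 °C; evaporated, used crude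
Reagents that add atoms: oxalyl chloride, O=C(Cl)C(=O)Cl
Why: Vilsmeier-type activation converts the acid into the acid chloride under mild conditions that the aryl silyl ether survives.

Step 16
Reactants: 17 (1R,3E,8E)-2,2,9-trimethyl-5-methylidenecycloundeca-3,8-dien-1-ol; 21 4-[(tert-butyldimethylsilyl)oxy]-3-methoxybenzoyl chloride
Product: 22 (1R,3E,8E)-2,2,9-trimethyl-5-methylidenecycloundeca-3,8-dien-1-yl 4-[(tert-butyldimethylsilyl)oxy]-3-methoxybenzoate
Conditions: 21 (3 equiv), DMAP (2 equiv), Et3N (4 equiv), CH2Cl2, 25 to 40 °C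
Reagents that add atoms: none
Why: DMAP-catalysed acylation through the N-acylpyridinium ion, forced with stoichiometric DMAP and excess acid chloride because the carbinol is hindered by C11, and as only the O–H bond reacts the C10 configuration is retained.

Step 17
Reactants: 22 the O-silyl vanillate
Product: 23 (1R,3E,8E)-2,2,9-trimethyl-5-methylidenecycloundeca-3,8-dien-1-yl 4-hydroxy-3-methoxybenzoate (target)
Conditions: TBAF (1.2 equiv), AcOH (1.2 equiv), THF, 0 °C
Reagents that add atoms: none
Why: Fluoride desilylation of the aryl silyl ether is fast at 0 °C, and acetic acid buffering keeps the liberated phenoxide from attacking the hindered benzoate.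

Compound list
1 | geranyl acetate | CC(=O)OC/C=C(\C)CCC=C(C)C | starting material
2 | 6,7-epoxygeranyl acetate (racemic at the oxirane carbon) | CC(=O)OC/C=C(\C)CCC1OC1(C)C | intermediate
3 | (2E)-3-methyl-6-oxohex-2-en-1-yl acetate | CC(=O)OC/C=C(\C)CCC=O | intermediate
4 | methyl trimethylsilyl dimethylketene acetal | COC(O[Si](C)(C)C)=C(C)C | starting material
5 | methyl (3R,6E)-8-acetoxy-3-hydroxy-2,2,6-trimethyloct-6-enoate | COC(=O)C(C)(C)[C@H](O)CC/C(C)=C/COC(C)=O | intermediate
6 | methyl (3R,6E)-3,8-dihydroxy-2,2,6-trimethyloct-6-enoate | COC(=O)C(C)(C)[C@H](O)CC/C(C)=C/CO | intermediate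
7 | methyl (3R,6E)-3,8-bis[(tert-butyldimethylsilyl)oxy]-2,2,6-trimethyloct-6-enoate | COC(=O)C(C)(C)[C@H](O[Si](C)(C)C(C)(C)C)CC/C(C)=C/CO[Si](C)(C)C(C)(C)C | intermediate
8 | (3R,6E)-3,8-bis[(tert-butyldimethylsilyl)oxy]-2,2,6-trimethyloct-6-en-1-ol | OCC(C)(C)[C@H](O[Si](C)(C)C(C)(C)C)CC/C(C)=C/CO[Si](C)(C)C(C)(C)C | intermediate
9 | (3R,6E)-3,8-bis[(tert-butyldimethylsilyl)oxy]-2,2,6-trimethyloct-6-enal | O=CC(C)(C)[C@H](O[Si](C)(C)C(C)(C)C)CC/C(C)=C/CO[Si](C)(C)C(C)(C)C | intermediate
10 | 2-(dichloromethyl)-4,4,5,5-tetramethyl-1,3,2-dioxaborolane | ClC(Cl)B1OC(C)(C)C(C)(C)O1 | starting material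
11 | 2-[(1E,4R,7E)-4,9-bis[(tert-butyldimethylsilyl)oxy]-3,3,7-trimethylnona-1,7-dien-1-yl]-4,4,5,5-tetramethyl-1,3,2-dioxaborolane | CC1(C)OB(/C=C/C(C)(C)[C@H](O[Si](C)(C)C(C)(C)C)CC/C(C)=C/CO[Si](C)(C)C(C)(C)C)OC1(C)C | intermediate
12 | 2-bromoprop-2-en-1-ol | C=C(Br)CO | starting material
13 | (3E,6R,9E)-6,11-bis[(tert-butyldimethylsilyl)oxy]-5,5,9-trimethyl-2-methylideneundeca-3,9-dien-1-ol | C=C(CO)/C=C/C(C)(C)[C@H](O[Si](C)(C)C(C)(C)C)CC/C(C)=C/CO[Si](C)(C)C(C)(C)C | intermediate
14 | (2E,6R,8E)-6-[(tert-butyldimethylsilyl)oxy]-3,7,7-trimethyl-10-methylideneundeca-2,8-diene-1,11-diol | C=C(CO)/C=C/C(C)(C)[C@H](O[Si](C)(C)C(C)(C)C)CC/C(C)=C/CO | intermediate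
15 | tert-butyl{[(2E,6R,8E)-1,11-dibromo-3,7,7-trimethyl-10-methylideneundeca-2,8-dien-6-yl]oxy}dimethylsilane (key-step precursor) | C=C(CBr)/C=C/C(C)(C)[C@H](O[Si](C)(C)C(C)(C)C)CC/C(C)=C/CBr | intermediate
16 | tert-butyldimethyl{[(1R,3E,8E)-2,2,9-trimethyl-5-methylidenecycloundeca-3,8-dien-1-yl]oxy}silane (key-step product) | C=C1/C=C/C(C)(C)[C@H](O[Si](C)(C)C(C)(C)C)CC/C(C)=C/CC1 | intermediate
17 | (1R,3E,8E)-2,2,9-trimethyl-5-methylidenecycloundeca-3,8-dien-1-ol | C=C1/C=C/C(C)(C)[C@H](O)CC/C(C)=C/CC1 | intermediate
18 | vanillic acid | COc1cc(C(=O)O)ccc1O | starting material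
19 | tert-butyldimethylsilyl 4-[(tert-butyldimethylsilyl)oxy]-3-methoxybenzoate | COc1cc(C(=O)O[Si](C)(C)C(C)(C)C)ccc1O[Si](C)(C)C(C)(C)C | intermediate (not isolated)
20 | 4-[(tert-butyldimethylsilyl)oxy]-3-methoxybenzoic acid | COc1cc(C(=O)O)ccc1O[Si](C)(C)C(C)(C)C | intermediate
21 | 4-[(tert-butyldimethylsilyl)oxy]-3-methoxybenzoyl chloride | COc1cc(C(Cl)=O)ccc1O[Si](C)(C)C(C)(C)C | intermediate
22 | (1R,3E,8E)-2,2,9-trimethyl-5-methylidenecycloundeca-3,8-dien-1-yl 4-[(tert-butyldimethylsilyl)oxy]-3-methoxybenzoate | C=C1/C=C/C(C)(C)[C@H](OC(=O)c2ccc(O[Si](C)(C)C(C)(C)C)c(OC)c2)CC/C(C)=C/CC1 | intermediate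
23 | (1R,3E,8E)-2,2,9-trimethyl-5-methylidenecycloundeca-3,8-dien-1-yl 4-hydroxy-3-methoxybenzoate | C=C1/C=C/C(C)(C)[C@H](OC(=O)c2ccc(O)c(OC)c2)CC/C(C)=C/CC1 | target

Total step count: 17. Longest linear sequence: 15 steps (steps 1–13, 16 and 17, from geranyl acetate).

Steps most likely to fail

Step 12. The C5–C6–C7 allyl unit may exchange its two geometries on nickel before the C–C bond forms, so that ring closure gives the 6Z ring or a mixture; chains may also couple with one another instead of closing. Fallback (sets out from 13, returns at 16): the reductive coupling is replaced by intramolecular alkylation of a sulfone-stabilised allyl anion, which forms the same C4–C5 bond without placing the C6=C7 alkene in a metal-bound allyl. Compound 13 is acetylated (Ac2O, pyridine, DMAP) to the C4 acetate F1. Selective removal of the C5 silyl group (HF·pyridine, pyridine, THF, 0 °C) gives the C5 alcohol F2, and Appel bromination (CBr4, PPh3) gives the C5 bromide F3. Displacement with sodium benzenesulfinate (DMF, 25 °C) gives the C5 phenyl sulfone F4. Methanolysis (K2CO3, MeOH) frees the C4 alcohol F5, which is converted (CBr4, PPh3) into the C4 bromide F6. Slow addition of F6 to LiHMDS in THF (−78 to 0 °C, high dilution) should close the ring by attack of the C5 α-sulfonyl carbanion on the C3 allyl unit (SN2 or SN2′, constitutionally the same), giving the macrocyclic C5 sulfone F7 as a mixture of C5 epimers. Palladium-catalysed reductive desulfonylation (PdCl2(dppp), LiBHEt3, THF, 0 °C), which delivers hydride to the less substituted allyl terminus C5, then gives 16.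

Step 13. Cleavage of the silyl ether shielded by C11 may be very slow, and forcing fluoride or a switch to acidic reagents may erode the macrocyclic triene through transannular or allylic processes. Fallback (sets out from 13, returns at 17): the silyl group is removed before the ring exists and the nickel step is run on the free carbinol. Global desilylation of 13 (TBAF, THF, 60 °C, tolerated by the acyclic dienol) gives the triol F8. Appel bromination at −30 °C with 2.1 equiv of CBr4/PPh3 should convert only the two primary allylic hydroxyls, the carbinol next to C11 being too hindered, and gives the dibromo alcohol F9. This is used at once, because the free hydroxyl can close onto the C5–C7 allyl bromide, and cyclised with Ni(CO)4 as in step 12 to give 17.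

Step 8. Addition of the geminal dichromium reagent to a carbonyl shielded by the quaternary carbon may be slow, allowing reduction or pinacol coupling of the aldehyde and erosion of E selectivity. Fallback (sets out from 9, returns at 11): the alkenylboronate is reached through an alkyne instead of a carbonyl olefination. Seyferth–Gilbert homologation of 9 with the Ohira–Bestmann reagent (K2CO3, MeOH; the aldehyde cannot enolise) gives the terminal alkyne F10. Zirconocene-catalysed hydroboration with pinacolborane (Cp2Zr(H)Cl cat., Et3N cat., 60 °C), a syn addition that places boron on the terminal carbon, gives 11.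

Further compounds
F1 | step 12 | (3E,6R,9E)-6,11-bis[(tert-butyldimethylsilyl)oxy]-5,5,9-trimethyl-2-methylideneundeca-3,9-dien-1-yl acetate (C4 acetate) | C=C(COC(C)=O)/C=C/C(C)(C)[C@H](O[Si](C)(C)C(C)(C)C)CC/C(C)=C/CO[Si](C)(C)C(C)(C)C
F2 | step 12 | (3E,6R,9E)-6-[(tert-butyldimethylsilyl)oxy]-11-hydroxy-5,5,9-trimethyl-2-methylideneundeca-3,9-dien-1-yl acetate (C5 alcohol) | C=C(COC(C)=O)/C=C/C(C)(C)[C@H](O[Si](C)(C)C(C)(C)C)CC/C(C)=C/CO
F3 | step 12 | (3E,6R,9E)-11-bromo-6-[(tert-butyldimethylsilyl)oxy]-5,5,9-trimethyl-2-methylideneundeca-3,9-dien-1-yl acetate (C5 bromide) | C=C(COC(C)=O)/C=C/C(C)(C)[C@H](O[Si](C)(C)C(C)(C)C)CC/C(C)=C/CBr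
F4 | step 12 | (3E,6R,9E)-6-[(tert-butyldimethylsilyl)oxy]-5,5,9-trimethyl-2-methylidene-11-(phenylsulfonyl)undeca-3,9-dien-1-yl acetate (C5 phenyl sulfone) | C=C(COC(C)=O)/C=C/C(C)(C)[C@H](O[Si](C)(C)C(C)(C)C)CC/C(C)=C/CS(=O)(=O)c1ccccc1
F5 | step 12 | (3E,6R,9E)-6-[(tert-butyldimethylsilyl)oxy]-5,5,9-trimethyl-2-methylidene-11-(phenylsulfonyl)undeca-3,9-dien-1-ol (C4 alcohol) | C=C(CO)/C=C/C(C)(C)[C@H](O[Si](C)(C)C(C)(C)C)CC/C(C)=C/CS(=O)(=O)c1ccccc1
F6 | step 12 | {[(2E,6R,8E)-11-bromo-3,7,7-trimethyl-10-methylidene-1-(phenylsulfonyl)undeca-2,8-dien-6-yl]oxy}(tert-butyl)dimethylsilane (C4 bromide) | C=C(CBr)/C=C/C(C)(C)[C@H](O[Si](C)(C)C(C)(C)C)CC/C(C)=C/CS(=O)(=O)c1ccccc1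
F7 | step 12 | tert-butyldimethyl{[(1R,3E,8E)-2,2,9-trimethyl-5-methylidene-7-(phenylsulfonyl)cycloundeca-3,8-dien-1-yl]oxy}silane (macrocyclic C5 sulfone, both epimers at the sulfonyl carbon) | C=C1/C=C/C(C)(C)[C@H](O[Si](C)(C)C(C)(C)C)CC/C(C)=C/C(S(=O)(=O)c2ccccc2)C1
F8 | step 13 | (2E,6R,8E)-3,7,7-trimethyl-10-methylideneundeca-2,8-diene-1,6,11-triol | C=C(CO)/C=C/C(C)(C)[C@H](O)CC/C(C)=C/CO
F9 | step 13 | (2E,6R,8E)-1,11-dibromo-3,7,7-trimethyl-10-methylideneundeca-2,8-dien-6-ol | C=C(CBr)/C=C/C(C)(C)[C@H](O)CC/C(C)=C/CBr
F10 | step 8 | (4R,7E)-4,9-bis[(tert-butyldimethylsilyl)oxy]-3,3,7-trimethylnon-7-en-1-yne | C#CC(C)(C)[C@H](O[Si](C)(C)C(C)(C)C)CC/C(C)=C/CO[Si](C)(C)C(C)(C)C
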